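The route rests on cutting the two aryl–carbonyl bonds of the quinone ring, C1–C8a and C4–C4a. Without its aryl group the benzo ring (C4a, C5, C6-Me, C7-Me, C8, C8a) is symmetric, so a symmetric 4,5-dimethylbenzyne can be joined to 3-methoxyfuran by a Diels–Alder reaction with no regiochemical question. Acid then opens the oxygen bridge so that the hydroxyl remains on C1, beside the methoxy carbon C2. This one free hydroxyl then steers a palladium-catalysed peri C–H arylation to C8, and oxidation at C4 gives the quinone. The precursor of the key step is simply an ortho-silylaryl triflate and the furan.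

Key step: step 1

Assumption: the target is drawn without an axial descriptor, so the C8–aryl axis is formed without control; compounds 1, 2 and 6 are taken as catalogue compounds, and naphthalene locants of the target are used throughout.

Step 1
Reactants: 1 4,5-dimethyl-2-(trimethylsilyl)phenyl trifluoromethanesulfonate; 2 3-methoxyfuran
Product: 5 2-methoxy-6,7-dimethylnaphthalen-1-ol, via 4,5-dimethylbenzyne 3 (not isolated), via oxabicyclic cycloadduct 4 (not isolated)
Conditions: CsF, MeCN, rt; then CF3CO2H (cat.), CH2Cl2, 0 °C
Reagents that add atoms: none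
Why: Fluoride attack on silicon expels triflate to give the symmetric aryne 3, whose strained in-plane π bond adds across C2 and C5 of the electron-rich furan 2 in a concerted, suprafacial [4+2] cycloaddition that forms both aryl–carbon bonds (C1–C8a and C4–C4a) at once. The closest known reaction type is the Diels–Alder reaction of an aryne (from fluoride-induced 1,2-elimination of an ortho-silylaryl triflate) with a furan, followed by acid isomerisation of the 1,4-epoxy-1,4-dihydronaphthalene to a 1-naphthol. The new six-membered carbocycle is closed by this cycloaddition as a bridged 7-oxabicyclo[2.2.1]heptadiene. The two bridgehead stereocentres of 4 arise as a racemate, their relative configuration is fixed by the oxygen bridge, and both vanish on aromatisation, so no stereocontrol is needed. The cycloaddition needs no regiocontrol because the mirror-symmetric aryne makes both orientations identical; the selectivity needed lies in the opening, where protonated 4 should ionise only at C4–O, since that cation is a vinylogous oxocarbenium ion stabilised by the C2 methoxy group, so that loss of H1 leaves the hydroxyl on C1 next to the methoxy carbon.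

Step 2
Reactants: 5 2-methoxy-6,7-dimethylnaphthalen-1-ol; 6 1-iodo-2,4,5-trimethoxybenzene
Product: 7 2-methoxy-6,7-dimethyl-8-(2,4,5-trimethoxyphenyl)naphthalen-1-ol
Conditions: Pd(OAc)2 (10 mol %), Cs2CO3, 4 Å MS, DMF, 110 °C, N2
Reagents that add atoms: none
Why: Hydroxyl-directed palladium-catalysed peri C–H arylation of a 1-naphthol with an aryl iodide: the arylpalladium iodide from 6 binds the caesium naphtholate of 5, palladates the only C–H within reach of oxygen (C8, five-membered oxapalladacycle; C2 is blocked by the methoxy group) and reductively eliminates to the biaryl.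

Step 3
Reactants: 7 2-methoxy-6,7-dimethyl-8-(2,4,5-trimethoxyphenyl)naphthalen-1-ol
Product: 8 2-methoxy-6,7-dimethyl-8-(2,4,5-trimethoxyphenyl)naphthalene-1,4-dione (target)
Conditions: (KSO3)2NO (Fremy's salt, 2.2 equiv), KH2PO4, acetone–H2O, rt
Reagents that add atoms: potassium nitrosodisulfonate (Fremy's salt), [K+].[K+].[O]N(S(=O)(=O)[O-])S(=O)(=O)[O-]
Why: Teuber oxidation: the nitrosodisulfonate radical removes the phenolic hydrogen, a second equivalent couples through oxygen at the free para position C4 (the ortho position C2 carries the methoxy group), and loss of imidodisulfonate leaves the para-quinone, while the trimethoxyphenyl ring should be inert to this reagent.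

Compound list
1 | 4,5-dimethyl-2-(trimethylsilyl)phenyl trifluoromethanesulfonate | Cc1cc(OS(=O)(=O)C(F)(F)F)c(cc1C)[Si](C)(C)C | starting material
2 | 3-methoxyfuran | COc1ccoc1 | starting material
3 | 4,5-dimethylbenzyne (1,2-didehydro-4,5-dimethylbenzene) | CC1=CC#CC=C1C | intermediate
4 | 2-methoxy-6,7-dimethyl-1,4-dihydro-1,4-epoxynaphthalene, racemic, bridgeheads joined cis by the oxygen bridge (one enantiomer drawn) | COC1=C[C@H]2O[C@@H]1c1cc(C)c(C)cc12 | intermediate
5 | 2-methoxy-6,7-dimethylnaphthalen-1-ol | COc1ccc2cc(C)c(C)cc2c1O | intermediate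
6 | 1-iodo-2,4,5-trimethoxybenzene | COc1cc(OC)c(OC)cc1I | starting material
7 | 2-methoxy-6,7-dimethyl-8-(2,4,5-trimethoxyphenyl)naphthalen-1-ol | COc1ccc2cc(C)c(C)c(-c3cc(OC)c(OC)cc3OC)c2c1O | intermediate
8 | 2-methoxy-6,7-dimethyl-8-(2,4,5-trimethoxyphenyl)naphthalene-1,4-dione | COC1=CC(=O)c2cc(C)c(C)c(-c3cc(OC)c(OC)cc3OC)c2C1=O | target

Total step count: 3
Longest linear sequence: 3 steps (1 → 5 → 7 → 8)

Steps most likely to fail

Step 2. Palladation at C8 may be slow because this C–H is flanked by the C7 methyl group, and reductive elimination must form a biaryl hindered on three sides; oxidative self-coupling of the electron-rich naphtholate at C4 could then take over. The fallback sets out from 5 and returns at 7, replacing the catalytic C–H arylation by stoichiometric directed metalation and cross-coupling. Compound 5 would be O-carbamoylated (NaH, ClCONEt2, THF) to 2-methoxy-6,7-dimethylnaphthalen-1-yl N,N-diethylcarbamate F1. With C2 blocked, s-BuLi/TMEDA (THF, −78 °C) should metalate the peri position under carbamate direction to the 8-lithio carbamate F2. ZnCl2 would convert this into the arylzinc chloride F3, and Negishi coupling with 6 (Pd2(dba)3, SPhos, THF, 60 °C) should give the 8-aryl carbamate F4. KOH in aqueous ethanol at reflux would then free 7.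

Step 1. Acid may hydrolyse or polymerise the enol ether of 2 or 4 faster than the bridge opens, with loss of the methyl ether. The fallback sets out from 1 and returns at 5, carrying a bromine through the opening in place of the acid-labile methoxy group. The aryne 3 from 1 (CsF, MeCN) would be trapped with 3-bromofuran to give racemic 2-bromo-6,7-dimethyl-1,4-dihydro-1,4-epoxynaphthalene F5, which has no enol ether. Acid (HCl, MeOH) should open it by the same C4–O ionisation to 2-bromo-6,7-dimethylnaphthalen-1-ol F6. An Ullmann-type methoxylation (NaOMe, CuI, MeOH–DMF, 110 °C) would then give 5.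

Step 3. The oxidant may attack the methoxy-bearing ortho carbon C2 instead of C4, with loss of methanol and formation of an ortho-quinone. The fallback sets out from 7 and returns at 8, fixing the C4 heteroatom by electrophilic substitution before any oxidation. Azo coupling of 7 with benzenediazonium chloride (aq. NaOH, pyridine, 0 °C) can occur only at C4 and would give 2-methoxy-6,7-dimethyl-4-[(E)-phenyldiazenyl]-8-(2,4,5-trimethoxyphenyl)naphthalen-1-ol F7. Reduction with Na2S2O4 would give 4-amino-2-methoxy-6,7-dimethyl-8-(2,4,5-trimethoxyphenyl)naphthalen-1-ol F8. FeCl3 in dilute HCl should oxidise this para-aminophenol to the 4-imino-naphthalen-1(4H)-one F9, which hydrolyses in the same flask to 8.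

Further compounds
F1 | step 2 | 2-methoxy-6,7-dimethylnaphthalen-1-yl N,N-diethylcarbamate | CCN(CC)C(=O)Oc1c(OC)ccc2cc(C)c(C)cc12
F2 | step 2 | 8-lithio-2-methoxy-6,7-dimethylnaphthalen-1-yl N,N-diethylcarbamate | CCN(CC)C(=O)Oc1c(OC)ccc2cc(C)c(C)c([Li])c12
F3 | step 2 | 8-(chlorozincio)-2-methoxy-6,7-dimethylnaphthalen-1-yl N,N-diethylcarbamate | CCN(CC)C(=O)Oc1c(OC)ccc2cc(C)c(C)c([Zn]Cl)c12
F4 | step 2 | 2-methoxy-6,7-dimethyl-8-(2,4,5-trimethoxyphenyl)naphthalen-1-yl N,N-diethylcarbamate | CCN(CC)C(=O)Oc1c(OC)ccc2cc(C)c(C)c(-c3cc(OC)c(OC)cc3OC)c12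
F5 | step 1 | 2-bromo-6,7-dimethyl-1,4-dihydro-1,4-epoxynaphthalene, racemic (one enantiomer drawn) | BrC1=C[C@H]2O[C@@H]1c1cc(C)c(C)cc12
F6 | step 1 | 2-bromo-6,7-dimethylnaphthalen-1-ol | Oc1c(Br)ccc2cc(C)c(C)cc12
F7 | step 3 | 2-methoxy-6,7-dimethyl-4-[(E)-phenyldiazenyl]-8-(2,4,5-trimethoxyphenyl)naphthalen-1-ol | COc1cc(/N=N/c2ccccc2)c2cc(C)c(C)c(-c3cc(OC)c(OC)cc3OC)c2c1O
F8 | step 3 | 4-amino-2-methoxy-6,7-dimethyl-8-(2,4,5-trimethoxyphenyl)naphthalen-1-ol | COc1cc(N)c2cc(C)c(C)c(-c3cc(OC)c(OC)cc3OC)c2c1O
F9 | step 3 | 4-imino-2-methoxy-6,7-dimethyl-8-(2,4,5-trimethoxyphenyl)naphthalen-1(4H)-one | COC1=CC(=N)c2cc(C)c(C)c(-c3cc(OC)c(OC)cc3OC)c2C1=O
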